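Atom labels follow chromanone numbering throughout: O1, C2, C3, C4, C4a, C5, C6, C7, C8, C8a. "cb" stands for the (1S,3R)-2,2-dimethyl-3-(prop-1-en-2-yl)cyclobutyl group.

## The problem

Target 33 is a dearomatised acylphloroglucinol. Ring B (C4a, C5, C6, C7, C8, C8a) is a cyclohexa-2,4-dienone, fused along C4a–C8a to a 2,3-dimethyl-2,3-dihydropyran-4-one (ring A: O1, C2, C3, C4). C8 carries a prenyl group and, through one methylene, a cis-1,3-disubstituted 2,2-dimethylcyclobutane (ring C).

Every carbon of ring B is substituted. Its three oxygens differ (O1 alkylated, O5 a free enol, O7 a ketone), so they must be told apart, with the acyl carbon C4 placed at C4a and the hexanoic acid branch at C6.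

The six stereocentres fall into four isolated sets: the cyclobutane pair, C8, the side-chain methine, and C2/C3. Only C2 and C3 are close enough to control each other, so each set must be imported or set on its own.

C8 is the hard one. It is quaternary, both of its carbon substituents begin with CH2, and the nearest stereocentres (C2 across O1, the cyclobutane CH, the methine across C7) are three bonds away.

The 2,3-cis arrangement is the less stable one. C3 lies alpha to the C4 ketone and O1 is a beta leaving group, so base or strong acid late in the route would epimerise C3 or open ring A.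

The prenyl and isopropenyl alkenes and the strained ring C rule out strong protic or Lewis acids, hydrogenation and unselective oxidants. The enolised tricarbonyl is acidic and easily O-acylated.

The feature that opens the way is the sequence C7 ketone, sp3 C8, C6=C5, C4a=C8a. Ring B is the valence isomer of the dienylketene O=C7=C6–C5=C4a–C8a=C8. Since C8 bears no hydrogen, closing that ketene cannot run on to a phenol.

## Retrosynthesis

**33 to 32 (two O–Si bonds).** The C5 enol and the carboxylic acid are both masked as triisopropylsilyl derivatives.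
- An alkyl ester would need hydroxide in the last step, exactly where C3 is most exposed.
- A silyl ester is no more labile than the vinylogous silyl ester at O5 that the key step creates anyway, so it adds no new liability.
- The forward step only has to deliver fluoride under buffered conditions.

**32 to 30 and 29 (C4–C4a).** Ring A is opened at the acyl–ring bond.
- The neighbouring cuts at O1 (oxa-Michael closure onto a tigloyl group) would build C2 and C3 under equilibrating conditions and favour the trans isomer.
- Cutting C4–C4a leaves both centres as spectators.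
- C4a is the only ring CH in 29, and O1 is already tied to C2, so closure has a single regiochemical outcome.
- The forward reaction needs a mild intramolecular C-acylation from acid 30, freed from allyl ester 29 under neutral conditions.

**29 to 27 (C7–C8, key step).**
- Cutting a C8–CH2 bond instead would mean alkylative dearomatisation, which has C versus O and positional ambiguity and no facial control.
- Cutting C7–C8 turns the ring into dienylketene 28, which is reached from cyclobutenone 27 simply by heating.
- The precursor has no quaternary carbon.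
- The stereocentre at C4a of 27 and the enol ether geometry are both erased on closure, so every isomer of 27 gives the same two C8 epimers.
- The forward reaction must favour one face of C8a=C8. The plan budgets for a weak preference by recycling the wrong epimer photochemically.

**27 to 17 and 24 (C6–C7 and C4a–C5).** The cyclobutenone is the [2+2] adduct of vinylketene 26 and siloxyalkyne 24.
- The polarity fixes the regiochemistry: the ketene carbonyl carbon bonds to the nucleophilic alkyne carbon.
- The cut divides the molecule into two halves of similar size. Four ring carbons come from acid 17 (through acid chloride 25) and two from 24.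
- The ketene must be generated at or below room temperature so that 27 survives.

**17 to 16, then 12 and 15 (O1–C2).**
- The enol ether oxygen is joined to C2 by substitution with inversion, so the easily made anti hydroxy ester 15 gives the syn array that becomes the cis ring.
- The alternative cut at O1–C8a (addition–elimination with retention) needs the less accessible syn alcohol and is kept in reserve.
- A fluoride-labile ester in 16 lets the acrylate carboxyl be freed beside the allyl ester.

**12 to 10 and 11, 10 to 9 and 5, 9 to 6 and 7 (both C8–CH2 bonds).**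
- Two successive gamma-alkylations of an acetoacetate dianion attach the cyclobutylmethyl and prenyl groups to the carbon that becomes C8.
- The hindered iodide 5 meets the unhindered dianion first. The reactive bromide 11 meets the hindered dianion second.
- The stereocentre formed in 12 does not matter, because it becomes sp2 in 26.

**5 to 4, 3, 2 and 1 (ring C from the chiral pool).** Oxidative cleavage of 1 gives the cis cyclobutane with both centres in the absolute configuration of 33. Only methylenation, reduction and iodination remain.

**15 to 14 and 13 (C3–CH3).** Chelate-controlled methylation of the dianion of 13 sets C3 relative to the existing carbinol centre. Ester exchange then installs the allyl group.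

**24 to 22, 21, 20, then 18 and 19 (methine–alkyne bond).**
- The side-chain methine is set by catalytic asymmetric conjugate alkynylation of enal 18 with 19.
- This delivers the alkyne carbon that becomes C6 and the carboxyl carbon in the correct 1,3-relationship.
- Oxidation, desilylation and oxygenation of the acetylide (through ynolate 23) complete the fragment.

## Roads not taken

**Alternative 1:** Ring A is cut at C2–C3 and O1–C8a.

In the forward sense the Z enol silane A2 (a finished ring B carrying an 8a-methoxy group and the O5 enol lactone) adds through C3 to Lewis-acid-bound acetaldehyde A3. The aldolate oxygen then expels methoxide from C8a to give the enol lactone A1.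

- *Merits:* two bonds and a ring form in one late operation from a two-carbon reagent. The lactone masks O5 and the acid together. No Friedel–Crafts step is needed, so this endgame is shorter than the chosen one.
- *Weak points:* A2 already contains C8, so the hardest stereocentre is only moved upstream. C2 and C3 must be induced by distant stereocentres or by a chiral Lewis acid. The small aldehyde A3 gives poor simple diastereoselection in Mukaiyama aldol reactions. The cis product sits under Lewis-acidic, equilibrating conditions.
- *Comparison:* the chosen plan imports C2 and C3 as a defined pair from the chiral pool and never makes or breaks a bond at either after step 10. It pays with a less certain ring closure (step 19).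

**Alternative 2:** Ring B is cut at C4a–C8a and C6–C7.

The kinetic enolate of methyl ketone A6 is acylated at its methyl carbon by the quaternary malonyl chloride A5. A second deprotonation then closes the ring onto the methyl ester to give A4.

- *Merits:* robust anionic chemistry and real convergence. C8 exists as a configurationally fixed quaternary centre before the ring forms, so no helical question arises. In that respect it is better than the chosen plan.
- *Weak points:* a single diastereomer of A5 requires telling apart two carboxyl groups on a carbon whose other arms both start with CH2, which is the same recognition problem in another guise. A4 leaves O5, O7 and O8a undifferentiated, so ring A could close on either side of C4a. The side chain is at the alcohol level and needs a late oxidation beside an oxidisable enol.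
- *Comparison:* the chosen plan offers complete oxygen differentiation at the moment the ring forms, and a side chain already at the acid level.

**Alternative 3:** The C6–methine bond and the O5–acyl bond are cut.

One of the two ring CH carbons of the symmetric trione A8 adds to a catalyst-bound hex-2-enoyl unit derived from A9. The neighbouring enol oxygen is then acylated, giving A7.

- *Merits:* A8 is very short to make, and one catalytic step would set the methine and, by desymmetrisation, C8. If the catalyst performed, this would be the most step-economical route of all.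
- *Weak points:* the two CH positions differ only through prenyl versus cyclobutylmethyl on C8, far from the reacting carbon. The catalyst must therefore control the enoate face and also read a remote difference in a substrate that already carries stereocentres. Beta-alkyl enoyl acceptors are the less reactive class. C4a acylation and the O7/O8a distinction remain to be solved on A7.
- *Comparison:* the chosen plan shares the weakness at C8 and is longer. It sets the methine by an established reaction on a simple enal, and it offers a way to recycle the wrong C8 epimer, which a failed desymmetrisation does not.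

Key step: step 17

**Assumption 1:** (R)-DTBM-SEGPHOS is taken to deliver the 3S aldehyde 20 in step 12. If the sense of induction is the opposite, the equally available (S)-ligand is used.

**Assumption 2:** 12, 16, 17 and 25 are mixtures of epimers at the future C8. Compound 27 is drawn as one of its possible isomers (E enol ether, 4S). These elements are erased in steps 16 and 17.

## Steps

Step 1
Reactants: 1 (1R,5R)-(+)-verbenone
Product: 2 (1R,3S)-3-acetyl-2,2-dimethylcyclobutane-1-carboxylic acid (cis-pinononic acid)
Conditions: RuCl3·xH2O (cat.), NaIO4, MeCN/EtOAc/H2O, rt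
Reagents that add atoms: sodium periodate [Na+].[O-]I(=O)(=O)=O; water O
Why: Catalytic RuO4 cleaves the enone C=C, and the alpha-keto acid formed on the carbonyl side loses CO2 oxidatively (oxidative alkene cleavage). Both ring stereocentres of 1 are untouched, so the cis-1,3 relationship and absolute configuration of ring C are obtained directly.

Step 2
Reactants: 2 cis-pinononic acid
Product: 3 (1R,3R)-2,2-dimethyl-3-(prop-1-en-2-yl)cyclobutane-1-carboxylic acid
Conditions: MePPh3Br, KOt-Bu, THF, 0 °C to rt
Reagents that add atoms: methyltriphenylphosphonium bromide C[P+](c1ccccc1)(c1ccccc1)c1ccccc1.[Br-]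
Why: Wittig methylenation of the methyl ketone. The carboxylate formed first protects C1 from enolisation, and the unstabilised ylide should add faster than it enolises the ketone, so the cis arrangement should be kept.

Step 3
Reactants: 3 isopropenyl acid
Product: 4 [(1R,3R)-2,2-dimethyl-3-(prop-1-en-2-yl)cyclobutyl]methanol
Conditions: LiAlH4, Et2O, 0 °C to rt
Reagents that add atoms: none
Why: Hydride reduction of the acid. The isolated alkene is inert and no stereocentre is involved.

Step 4
Reactants: 4 cyclobutylmethanol
Product: 5 (1R,3R)-1-(iodomethyl)-2,2-dimethyl-3-(prop-1-en-2-yl)cyclobutane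
Conditions: I2, PPh3, imidazole, CH2Cl2, 0 °C to rt
Reagents that add atoms: iodine [I][I]
Why: Appel-type iodination by SN2 at the primary carbon. The neutral conditions avoid cyclobutylcarbinyl cation rearrangement.

Step 5
Reactants: 6 2,2,6-trimethyl-4H-1,3-dioxin-4-one; 7 2-(trimethylsilyl)ethanol
Product: 9 2-(trimethylsilyl)ethyl 3-oxobutanoate, via acetylketene 8 (not isolated)
Conditions: PhMe, 110 °C
Reagents that add atoms: none
Why: Thermal cycloreversion of 6 releases acetone and 8, which alcohol 7 captures. This is the standard acetoacetylation of alcohols.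

Step 6
Reactants: 9 2-(trimethylsilyl)ethyl 3-oxobutanoate; 5 cyclobutylmethyl iodide
Product: 10 2-(trimethylsilyl)ethyl 5-[(1R,3R)-2,2-dimethyl-3-(prop-1-en-2-yl)cyclobutyl]-3-oxopentanoate
Conditions: NaH, then n-BuLi, THF, 0 °C; 5, DMPU, 0 °C to rt
Reagents that add atoms: none
Why: Weiler dianion alkylation, in which the terminal carbanion is by far the more nucleophilic site. The cheap dianion is used in excess to offset the beta-branching of 5.

Step 7
Reactants: 10 beta-keto ester; 11 prenyl bromide
Product: 12 2-(trimethylsilyl)ethyl 4-(cb-methyl)-7-methyl-3-oxooct-6-enoate (both C4 epimers)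
Conditions: NaH, then n-BuLi, THF, 0 °C; 11, −78 to 0 °C
Reagents that add atoms: none
Why: A second Weiler dianion alkylation at the same gamma carbon, by direct SN2 on the reactive allylic bromide. The new centre (future C8) forms without control, which does not matter because it becomes sp2 in step 16.

Step 8
Reactants: 13 ethyl (S)-3-hydroxybutanoate
Product: 14 ethyl (2S,3S)-3-hydroxy-2-methylbutanoate
Conditions: LDA (2.2 equiv), THF, −78 to −20 °C; MeI, DMPU, −78 to 0 °C
Reagents that add atoms: iodomethane CI
Why: Fráter–Seebach alkylation. The chelated lithium alkoxide enolate is methylated on the face away from the carbinol methyl group, giving the anti (2S,3S) isomer and thereby the future C3.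

Step 9
Reactants: 14 anti hydroxy ethyl ester
Product: 15 prop-2-enyl (2S,3S)-3-hydroxy-2-methylbutanoate
Conditions: allyl alcohol (solvent), Ti(OEt)4 (cat.), reflux
Reagents that add atoms: allyl alcohol C=CCO
Why: Titanate-mediated transesterification is essentially neutral, so neither stereocentre is affected and no dehydration is expected. The allyl ester can later be removed without acid or base.

Step 10
Reactants: 12 branched beta-keto ester; 15 allyl anti hydroxy ester
Product: 16 (E)-beta-alkoxyacrylate carrying the (2R,3S)-configured O1–C2–C3–C4 chain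
Conditions: PPh3, DIAD, PhMe, 0 °C to rt
Reagents that add atoms: none
Why: Mitsunobu reaction. The enol oxygen of the acidic 1,3-dicarbonyl unit displaces the activated secondary hydroxyl by SN2 with inversion, so the 3S carbinol becomes C2 (R) and the anti pair becomes the syn pair needed for the cis ring. O-alkylation is the usual course for 1,3-dicarbonyl pronucleophiles with secondary alcohols. The geometry of the new C4a=C8a double bond is irrelevant because it is lost in step 16.

Step 11
Reactants: 16 beta-alkoxyacrylate
Product: 17 (E)-beta-alkoxyacrylic acid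
Conditions: TBAF, THF, 0 °C; aq NH4Cl
Reagents that add atoms: none
Why: Fluoride-induced fragmentation of the 2-(trimethylsilyl)ethyl ester leaves the allyl ester and the alkenes alone. Low temperature and short contact limit beta-elimination of the alkoxy ester.

Step 12
Reactants: 18 (E)-hex-2-enal; 19 (triisopropylsilyl)acetylene
Product: 20 (3S)-3-[(triisopropylsilyl)ethynyl]hexanal
Conditions: [Rh(OAc)(C2H4)2]2 (cat.), (R)-DTBM-SEGPHOS (cat.), MeOH, 40 °C
Reagents that add atoms: none
Why: Rhodium-catalysed asymmetric conjugate alkynylation of an enal. The bulky silyl group and ligand suppress alkyne dimerisation, and the chiral bisphosphine selects the enal face, setting the side-chain methine as S.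

Step 13
Reactants: 20 alkynyl aldehyde
Product: 21 (3S)-3-[(triisopropylsilyl)ethynyl]hexanoic acid
Conditions: NaClO2, NaH2PO4, 2-methylbut-2-ene, t-BuOH/H2O, rt
Reagents that add atoms: sodium chlorite [Na+].[O-]Cl=O
Why: Pinnick oxidation. The stereocentre is beta to the carbonyl group and cannot epimerise.

Step 14
Reactants: 21 silylalkynyl acid
Product: 22 (3S)-3-ethynylhexanoic acid
Conditions: TBAF, THF, rt
Reagents that add atoms: none
Why: Fluoride protodesilylation of the alkynylsilane; no other group is affected.

Step 15
Reactants: 22 (3S)-3-ethynylhexanoic acid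
Product: 24 triisopropylsilyl (3S)-3-[(triisopropylsilyloxy)ethynyl]hexanoate, via dilithium ynolate 23 (not isolated)
Conditions: n-BuLi (2 equiv), THF, −78 °C; t-BuOOLi (from t-BuOOH, LiN(SiMe3)2), −78 to 0 °C; TIPSOTf, −78 to 0 °C
Reagents that add atoms: tert-butyl hydroperoxide CC(C)(C)OO; triisopropylsilyl trifluoromethanesulfonate CC(C)[Si](C(C)C)(C(C)C)OS(=O)(=O)C(F)(F)F
Why: Oxidation of a lithium acetylide with lithium tert-butyl peroxide gives the ynolate, which bulky silyl triflates trap on oxygen. The lithium carboxylate is inert to base and peroxide and is silylated in the same operation, so no free acid ever meets the acid-sensitive siloxyalkyne.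

Step 16
Reactants: 17 beta-alkoxyacrylic acid; 24 siloxyalkyne
Product: 27 3-siloxy-4-alkenylcyclobut-2-enone (drawn as E enol ether and 4S epimer), via acid chloride 25 (not isolated), via vinylketene 26 (not isolated)
Conditions: 1-chloro-N,N,2-trimethylprop-1-enylamine, CH2Cl2, 0 °C; then slow addition to 24, Et3N, CH2Cl2, rt
Reagents that add atoms: none
Why: Ghosez's reagent forms 25 without free HCl, and 1,4-dehydrochlorination of this 3-alkoxyalk-2-enoyl chloride removes the C8 hydrogen to give 26. The ketene carbonyl carbon then bonds to the nucleophilic alkyne carbon in a regioselective [2+2] cycloaddition, the first half of the Danheiser benzannulation with siloxyalkynes. Room temperature keeps 27 closed, and neither the C4a centre nor the enol ether geometry needs to be uniform because step 17 erases both.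

Step 17
Reactants: 27 3-siloxy-4-alkenylcyclobut-2-enone
Product: 29 (8R)-cyclohexa-2,4-dienone bearing O5-TIPS together with the O1–C2–C3–C4 allyl ester chain, via dienylketene 28 (not isolated)
Conditions: PhMe (0.01 M, degassed), 90 °C
Reagents that add atoms: none
Why: Heating breaks the C7–C4a bond of 27 in a reversible conrotatory four-electron opening; the ketene with the alkenyl group turned outward can only revert, while inward rotation gives 28, in which C6 and C8a are cis on C5=C4a. In 28 the enol ether terminus C8 bonds to the ketene carbon C7 in a disrotatory six-electron electrocyclisation, closing ring B with all six triene atoms in the ring and forming the C7–C8 bond. This is the known thermal rearrangement of 4-alkenylcyclobutenones (the second half of the Danheiser benzannulation), and it must stop at the dienone because C8 has no hydrogen to lose. C8 is the only new stereocentre, and its configuration follows from the face of C8a=C8 that meets C7, that is, from the helical sense of 28 combined with the enol ether geometry; for the E isomer drawn, the 8R product arises from the sense that swings the inside cyclobutylmethyl group away from the incoming C7 onto the face it occupies in 33. The controlling elements are the C2 stereocentre on O1, whose C–H should lie beside C4a–H to relieve allylic strain and so place the ester branch and the methyl group on opposite faces, and the methine next to C7; this control is untested and only a modest preference should be expected. All isomers of 27 funnel into 29 and its C8 epimer, which are diastereomers and should be separable. High dilution and the absence of nucleophiles protect the ketene, and a temperature near 90 °C should stay below the onset of a Cope shift of the prenyl group from C8 to C4a.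

Step 18
Reactants: 29 (8R)-dienone allyl ester
Product: 30 (8R)-dienone C4 carboxylic acid
Conditions: Pd(PPh3)4 (cat.), N-methylaniline, THF, rt
Reagents that add atoms: none
Why: Tsuji–Trost deallylation, in which zerovalent palladium ionises the allyl ester and the weakly basic aniline traps the allyl fragment. C3, the silyl ester and the silyl enol ether should be untouched. Compound 30 is used at once to forestall silyl transfer to the free acid.

Step 19
Reactants: 30 dienone acid
Product: 32 O5-TIPS ether TIPS ester of 33, via acid chloride 31 (not isolated)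
Conditions: 1-chloro-N,N,2-trimethylprop-1-enylamine, CH2Cl2, 0 °C; AgOTf, 2,6-di-tert-butyl-4-methylpyridine, −78 to −20 °C
Reagents that add atoms: none
Why: Intramolecular Friedel–Crafts-type C-acylation of an enol ether. AgOTf removes chloride from 31, and the acylium equivalent is taken by C4a, the only ring CH and the beta carbon of the O1 enol ether, in a 6-(enolendo)-exo-trig closure of ring A. The hindered pyridine takes up the proton, protecting the alkenes and disfavouring ketene formation, so C2 and C3 should be carried over as the cis pair.

Step 20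
Reactants: 32 bis-silylated precursor
Product: 33 target
Conditions: HF·pyridine, pyridine, THF, 0 °C
Reagents that add atoms: none
Why: Fluoride cleaves the silyl ester and the vinylogous silyl ester together under buffered, near-neutral conditions. This avoids the hydroxide step that would endanger C3 and ring A.

## Compound list

1 | (1R,5R)-(+)-verbenone | O=C1C=C(C)[C@H]2C[C@@H]1C2(C)C | starting material
2 | (1R,3S)-3-acetyl-2,2-dimethylcyclobutane-1-carboxylic acid | CC(=O)[C@H]1C[C@@H](C(=O)O)C1(C)C | intermediate
3 | (1R,3R)-2,2-dimethyl-3-(prop-1-en-2-yl)cyclobutane-1-carboxylic acid | C=C(C)[C@H]1C[C@@H](C(=O)O)C1(C)C | intermediate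
4 | [(1R,3R)-2,2-dimethyl-3-(prop-1-en-2-yl)cyclobutyl]methanol | C=C(C)[C@H]1C[C@@H](CO)C1(C)C | intermediate
5 | (1R,3R)-1-(iodomethyl)-2,2-dimethyl-3-(prop-1-en-2-yl)cyclobutane | C=C(C)[C@H]1C[C@@H](CI)C1(C)C | intermediate
6 | 2,2,6-trimethyl-4H-1,3-dioxin-4-one | CC1=CC(=O)OC(C)(C)O1 | starting material
7 | 2-(trimethylsilyl)ethanol | C[Si](C)(C)CCO | starting material
8 | acetylketene (not isolated) | CC(=O)C=C=O | intermediate
9 | 2-(trimethylsilyl)ethyl 3-oxobutanoate | CC(=O)CC(=O)OCC[Si](C)(C)C | intermediate
10 | 2-(trimethylsilyl)ethyl 5-[(1R,3R)-2,2-dimethyl-3-(prop-1-en-2-yl)cyclobutyl]-3-oxopentanoate | C=C(C)[C@H]1C[C@@H](CCC(=O)CC(=O)OCC[Si](C)(C)C)C1(C)C | intermediate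
11 | prenyl bromide (1-bromo-3-methylbut-2-ene) | CC(C)=CCBr | starting material
12 | 2-(trimethylsilyl)ethyl 4-{[(1S,3R)-2,2-dimethyl-3-(prop-1-en-2-yl)cyclobutyl]methyl}-7-methyl-3-oxooct-6-enoate (both C4 epimers) | C=C(C)[C@H]1C[C@@H](CC(CC=C(C)C)C(=O)CC(=O)OCC[Si](C)(C)C)C1(C)C | intermediate
13 | ethyl (S)-3-hydroxybutanoate | O[C@@H](C)CC(=O)OCC | starting material
14 | ethyl (2S,3S)-3-hydroxy-2-methylbutanoate | O[C@@H](C)[C@H](C)C(=O)OCC | intermediate
15 | prop-2-enyl (2S,3S)-3-hydroxy-2-methylbutanoate | O[C@@H](C)[C@H](C)C(=O)OCC=C | intermediate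
16 | 2-(trimethylsilyl)ethyl (2E)-4-{[(1S,3R)-2,2-dimethyl-3-(prop-1-en-2-yl)cyclobutyl]methyl}-7-methyl-3-{[(2R,3S)-3-methyl-4-oxo-4-(prop-2-enyloxy)butan-2-yl]oxy}octa-2,6-dienoate (both C4 epimers) | C=C(C)[C@H]1C[C@@H](CC(CC=C(C)C)/C(O[C@H](C)[C@H](C)C(=O)OCC=C)=C\C(=O)OCC[Si](C)(C)C)C1(C)C | intermediate
17 | (2E)-4-{[(1S,3R)-2,2-dimethyl-3-(prop-1-en-2-yl)cyclobutyl]methyl}-7-methyl-3-{[(2R,3S)-3-methyl-4-oxo-4-(prop-2-enyloxy)butan-2-yl]oxy}octa-2,6-dienoic acid (both C4 epimers) | C=C(C)[C@H]1C[C@@H](CC(CC=C(C)C)/C(O[C@H](C)[C@H](C)C(=O)OCC=C)=C\C(=O)O)C1(C)C | intermediate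
18 | (E)-hex-2-enal | CCC/C=C/C=O | starting material
19 | (triisopropylsilyl)acetylene | C#C[Si](C(C)C)(C(C)C)C(C)C | starting material
20 | (3S)-3-[(triisopropylsilyl)ethynyl]hexanal | CC(C)[Si](C(C)C)(C(C)C)C#C[C@@H](CCC)CC=O | intermediate
21 | (3S)-3-[(triisopropylsilyl)ethynyl]hexanoic acid | CC(C)[Si](C(C)C)(C(C)C)C#C[C@@H](CCC)CC(=O)O | intermediate
22 | (3S)-3-ethynylhexanoic acid | C#C[C@@H](CCC)CC(=O)O | intermediate
23 | dilithium (3S)-3-(oxidoethynyl)hexanoate (ynolate carboxylate, not isolated) | [Li+].[Li+].[O-]C#C[C@@H](CCC)CC(=O)[O-] | intermediate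
24 | triisopropylsilyl (3S)-3-[(triisopropylsilyloxy)ethynyl]hexanoate | CC(C)[Si](C(C)C)(C(C)C)OC#C[C@@H](CCC)CC(=O)O[Si](C(C)C)(C(C)C)C(C)C | intermediate
25 | acid chloride of 17 (not isolated) | C=C(C)[C@H]1C[C@@H](CC(CC=C(C)C)/C(O[C@H](C)[C@H](C)C(=O)OCC=C)=C\C(=O)Cl)C1(C)C | intermediate
26 | prop-2-enyl (2S,3R)-3-{[(3E)-4-{[(1S,3R)-2,2-dimethyl-3-(prop-1-en-2-yl)cyclobutyl]methyl}-7-methyl-1-oxoocta-1,3,6-trien-3-yl]oxy}-2-methylbutanoate (vinylketene, not isolated) | O=C=C/C(O[C@H](C)[C@H](C)C(=O)OCC=C)=C(/CC=C(C)C)C[C@@H]1C[C@H](C(C)=C)C1(C)C | intermediate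
27 | (4S)-4-[(1E)-2-{[(1S,3R)-2,2-dimethyl-3-(prop-1-en-2-yl)cyclobutyl]methyl}-5-methyl-1-{[(2R,3S)-3-methyl-4-oxo-4-(prop-2-enyloxy)butan-2-yl]oxy}hexa-1,4-dien-1-yl]-2-[(3S)-1-oxo-1-(triisopropylsilyloxy)hexan-3-yl]-3-(triisopropylsilyloxy)cyclobut-2-en-1-one | O=C1C([C@@H](CCC)CC(=O)O[Si](C(C)C)(C(C)C)C(C)C)=C(O[Si](C(C)C)(C(C)C)C(C)C)[C@@H]1/C(O[C@H](C)[C@H](C)C(=O)OCC=C)=C(/CC=C(C)C)C[C@@H]2C[C@H](C(C)=C)C2(C)C | intermediate
28 | dienylketene O=C7=C6–C5(OTIPS)=C4a–C8a(OR)=C8, with C6 and C8a cis on C5=C4a and cyclobutylmethyl cis to C4a on C8a=C8 (not isolated) | O=C=C([C@@H](CCC)CC(=O)O[Si](C(C)C)(C(C)C)C(C)C)/C(O[Si](C(C)C)(C(C)C)C(C)C)=C\C(O[C@H](C)[C@H](C)C(=O)OCC=C)=C(\CC=C(C)C)C[C@@H]1C[C@H](C(C)=C)C1(C)C | intermediate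
29 | prop-2-enyl (2S,3R)-3-({(6R)-6-{[(1S,3R)-2,2-dimethyl-3-(prop-1-en-2-yl)cyclobutyl]methyl}-6-(3-methylbut-2-enyl)-5-oxo-4-[(3S)-1-oxo-1-(triisopropylsilyloxy)hexan-3-yl]-3-(triisopropylsilyloxy)cyclohexa-1,3-dien-1-yl}oxy)-2-methylbutanoate | C=C(C)[C@H]1C[C@@H](C[C@@]2(CC=C(C)C)C(=O)C([C@@H](CCC)CC(=O)O[Si](C(C)C)(C(C)C)C(C)C)=C(O[Si](C(C)C)(C(C)C)C(C)C)C=C2O[C@H](C)[C@H](C)C(=O)OCC=C)C1(C)C | intermediate
30 | free (2S,3R)-butanoic acid corresponding to 29 | C=C(C)[C@H]1C[C@@H](C[C@@]2(CC=C(C)C)C(=O)C([C@@H](CCC)CC(=O)O[Si](C(C)C)(C(C)C)C(C)C)=C(O[Si](C(C)C)(C(C)C)C(C)C)C=C2O[C@H](C)[C@H](C)C(=O)O)C1(C)C | intermediate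
31 | acid chloride of 30 (not isolated) | C=C(C)[C@H]1C[C@@H](C[C@@]2(CC=C(C)C)C(=O)C([C@@H](CCC)CC(=O)O[Si](C(C)C)(C(C)C)C(C)C)=C(O[Si](C(C)C)(C(C)C)C(C)C)C=C2O[C@H](C)[C@H](C)C(=O)Cl)C1(C)C | intermediate
32 | triisopropylsilyl ester and O5 triisopropylsilyl ether of 33 | C=C(C)[C@H]1C[C@@H](C[C@@]2(CC=C(C)C)C(=O)C([C@@H](CCC)CC(=O)O[Si](C(C)C)(C(C)C)C(C)C)=C(O[Si](C(C)C)(C(C)C)C(C)C)C3=C2O[C@H](C)[C@H](C)C3=O)C1(C)C | intermediate
33 | (3S)-3-[(2R,3S,8R)-8-{[(1S,3R)-2,2-dimethyl-3-(prop-1-en-2-yl)cyclobutyl]methyl}-5-hydroxy-2,3-dimethyl-8-(3-methylbut-2-enyl)-4,7-dioxo-3,4,7,8-tetrahydro-2H-chromen-6-yl]hexanoic acid | C=C(C)[C@H]1C[C@@H](C[C@@]2(CC=C(C)C)C(=O)C([C@@H](CCC)CC(=O)O)=C(O)C3=C2O[C@H](C)[C@H](C)C3=O)C1(C)C | target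

Total step count: 20.
Longest linear sequence: 13 steps from 1 (steps 1, 2, 3, 4, 6, 7, 10, 11, 16, 17, 18, 19, 20).

## Least certain steps

**Step 17 (key step).**
- *Risk:* the most likely failure is poor facial selectivity in the ring closure. The two helical senses of 28 differ only through stereocentres three bonds from C8, and a non-uniform enol ether geometry would blur any bias further. A secondary risk is a Cope shift of the prenyl group if the temperature has to be raised.
- *Fallback:* it sets out from 27. The closure is run as planned and the (8S)-dienone F1 is separated from 29. F1 is then irradiated at about 365 nm in degassed toluene at room temperature. This is the Barton–Quinkert photochemical ring opening of 6,6-disubstituted cyclohexa-2,4-dienones. With no nucleophile present it regenerates 28, which recloses thermally. Repeated cycles of separation and irradiation bring the material back to the route at 29.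

**Step 10.**
- *Risk:* elimination of the activated beta-hydroxy ester to the unsaturated ester is the main threat, because its alpha hydrogen is acidic and the pronucleophile is only moderately acidic and hindered. Slow consumption and some C-alkylation may add to the loss.
- *Fallback:* it forms O1–C8a instead of O1–C2 and sets out from 12.
  - Compound 12 is converted with NaH and Tf2O into the (Z)-enol triflate F2.
  - Separately, an Evans syn-aldol reaction of commercial (S)-4-benzyl-3-propionyloxazolidin-2-one with acetaldehyde (Bu2BOTf, Et3N) gives the syn aldol imide F3.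
  - Magnesium allyloxide (allyl alcohol, MeMgBr) turns F3 into prop-2-enyl (2S,3R)-3-hydroxy-2-methylbutanoate F4.
  - The sodium alkoxide of F4 displaces triflate from F2 by addition–elimination with retention at C2, which comes back to the route at 16.

**Step 16.**
- *Risk:* slow removal of the hindered tertiary gamma hydrogen may let the acid chloride acylate the siloxyalkyne or let the ketene dimerise. If warming is needed, premature opening of the cyclobutenone follows.
- *Fallback:* it sets out from 16 and moves the double bond first.
  - Photochemical deconjugation (254 nm, catalytic 1,2-dimethylimidazole) gives the beta,gamma-unsaturated ester F5.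
  - TBAF frees the acid F6, and Ghosez's reagent gives the acid chloride F7.
  - F7 has acidic alpha hydrogens and should lose HCl to Et3N at −20 °C by ordinary 1,2-elimination.
  - The resulting 26 is trapped by 24, and the route is rejoined at 27.

**Step 19.**
- *Risk:* C4a may be too weakly nucleophilic in the push–pull dienone. Loss of the O5 silyl group followed by O-acylation, or epimerisation at C3 through ketene formation from the activated acid, could then take over.
- *Fallback:* it lowers the oxidation level of the electrophile and sets out from 31.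
  - Palladium-catalysed reduction with Bu3SnH and Pd(PPh3)4 gives the aldehyde F8.
  - F8 should cyclise at −78 °C under MgBr2·OEt2 or BF3·OEt2 by addition of the enol ether carbon C4a to the aldehyde and loss of the C4a proton, giving the C4 alcohol F9 (either epimer).
  - Dess–Martin oxidation buffered with NaHCO3 returns to the route at 32.

**Step 15.**
- *Risk:* poor solubility and incomplete oxidation of the dilithiated acid, or silylation of the ynolate on carbon, would cut the supply of 24.
- *Fallback:* it sets out from 22.
  - Boc2O, DMAP and t-BuOH give tert-butyl (3S)-3-ethynylhexanoate F10.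
  - The same acetylide oxidation and silylation, now on a monoanion, give the siloxyalkyne F11.
  - Reaction with 17 under the conditions of step 16 gives the tert-butyl ester cyclobutenone F12.
  - TIPSOTf with 2,6-lutidine exchanges the tert-butyl ester for the silyl ester, rejoining the route at 27.

## Further compounds

F1 | step 17 | (8S)-dienone, C8 epimer of 29 | C=C(C)[C@H]1C[C@@H](C[C@]2(CC=C(C)C)C(=O)C([C@@H](CCC)CC(=O)O[Si](C(C)C)(C(C)C)C(C)C)=C(O[Si](C(C)C)(C(C)C)C(C)C)C=C2O[C@H](C)[C@H](C)C(=O)OCC=C)C1(C)C
F2 | step 10 | (Z)-enol triflate of 12 | C=C(C)[C@H]1C[C@@H](CC(CC=C(C)C)/C(OS(=O)(=O)C(F)(F)F)=C/C(=O)OCC[Si](C)(C)C)C1(C)C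
F3 | step 10 | (4S)-4-benzyl-3-[(2S,3R)-3-hydroxy-2-methylbutanoyl]oxazolidin-2-one | O=C1OC[C@H](Cc2ccccc2)N1C(=O)[C@@H](C)[C@@H](C)O
F4 | step 10 | prop-2-enyl (2S,3R)-3-hydroxy-2-methylbutanoate | O[C@H](C)[C@H](C)C(=O)OCC=C
F5 | step 16 | beta,gamma-unsaturated isomer of 16 (tetrasubstituted E enol ether) | C=C(C)[C@H]1C[C@@H](C/C(CC=C(C)C)=C(\CC(=O)OCC[Si](C)(C)C)O[C@H](C)[C@H](C)C(=O)OCC=C)C1(C)C
F6 | step 16 | beta,gamma-unsaturated acid from F5 | C=C(C)[C@H]1C[C@@H](C/C(CC=C(C)C)=C(\CC(=O)O)O[C@H](C)[C@H](C)C(=O)OCC=C)C1(C)C
F7 | step 16 | acid chloride of F6 | C=C(C)[C@H]1C[C@@H](C/C(CC=C(C)C)=C(\CC(=O)Cl)O[C@H](C)[C@H](C)C(=O)OCC=C)C1(C)C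
F8 | step 19 | C4 aldehyde corresponding to 30 | C=C(C)[C@H]1C[C@@H](C[C@@]2(CC=C(C)C)C(=O)C([C@@H](CCC)CC(=O)O[Si](C(C)C)(C(C)C)C(C)C)=C(O[Si](C(C)C)(C(C)C)C(C)C)C=C2O[C@H](C)[C@H](C)C=O)C1(C)C
F9 | step 19 | C4 alcohol corresponding to 32 (either C4 epimer) | C=C(C)[C@H]1C[C@@H](C[C@@]2(CC=C(C)C)C(=O)C([C@@H](CCC)CC(=O)O[Si](C(C)C)(C(C)C)C(C)C)=C(O[Si](C(C)C)(C(C)C)C(C)C)C3=C2O[C@H](C)[C@H](C)C3O)C1(C)C
F10 | step 15 | tert-butyl (3S)-3-ethynylhexanoate | C#C[C@@H](CCC)CC(=O)OC(C)(C)C
F11 | step 15 | tert-butyl (3S)-3-[(triisopropylsilyloxy)ethynyl]hexanoate | CC(C)[Si](C(C)C)(C(C)C)OC#C[C@@H](CCC)CC(=O)OC(C)(C)C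
F12 | step 15 | tert-butyl ester analogue of 27 | O=C1C([C@@H](CCC)CC(=O)OC(C)(C)C)=C(O[Si](C(C)C)(C(C)C)C(C)C)[C@@H]1/C(O[C@H](C)[C@H](C)C(=O)OCC=C)=C(/CC=C(C)C)C[C@@H]2C[C@H](C(C)=C)C2(C)C
A1 | alternative 1 | O5 enol lactone of 33 | C=C(C)[C@H]1C[C@@H](C[C@@]2(CC=C(C)C)C(=O)C3=C(OC(=O)C[C@@H]3CCC)C4=C2O[C@H](C)[C@H](C)C4=O)C1(C)C
A2 | alternative 1 | 8a-methoxy O5 enol lactone core bearing a (Z)-1-(trimethylsilyloxy)prop-1-enyl group at C4a | C=C(C)[C@H]1C[C@@H](C[C@@]2(CC=C(C)C)C(=O)C3=C(OC(=O)C[C@@H]3CCC)C(/C(O[Si](C)(C)C)=C/C)=C2OC)C1(C)C
A3 | alternative 1 | acetaldehyde | CC=O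
A4 | alternative 2 | C6-substituted 4,4-dialkyl trione (dienol form) with silyl-protected hydroxyethyl side chain | C=C(C)[C@H]1C[C@@H](C[C@@]2(CC=C(C)C)C(=O)C([C@@H](CCC)CCO[Si](C)(C)C(C)(C)C)=C(O)C=C2O)C1(C)C
A5 | alternative 2 | methyl 2-(chlorocarbonyl)-2-(cb-methyl)-5-methylhex-4-enoate (quaternary malonyl chloride) | C=C(C)[C@H]1C[C@@H](C[C@@](CC=C(C)C)(C(=O)OC)C(=O)Cl)C1(C)C
A6 | alternative 2 | (4S)-6-(tert-butyldimethylsilyloxy)-4-propylhexan-2-one | CC(=O)C[C@@H](CCC)CCO[Si](C)(C)C(C)(C)C
A7 | alternative 3 | O5 enol lactone of the core with C4a unsubstituted | C=C(C)[C@H]1C[C@@H](C[C@@]2(CC=C(C)C)C(=O)C3=C(OC(=O)C[C@@H]3CCC)C=C2O)C1(C)C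
A8 | alternative 3 | 2-(cb-methyl)-2-(3-methylbut-2-enyl)cyclohexane-1,3,5-trione | C=C(C)[C@H]1C[C@@H](CC2(CC=C(C)C)C(=O)CC(=O)CC2=O)C1(C)C
A9 | alternative 3 | (E)-hex-2-enoyl chloride | CCC/C=C/C(=O)Cl
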